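**Plan**

Retrosynthesis: the benzyl group on the C4' oxygen is removed first, then O1–C2 of ring C is cut (cyclodehydration), then C2–C3 (acyl shift from oxygen to carbon), and last the aryl ester C–O bond, which leads back to the ring A acetophenone and O-benzylsyringic acid.
Enabling feature: in ring A the C8a oxygen (the future O1) is ortho to the C4 carbonyl, so an aroyl group esterified on that oxygen lies within reach of the acetyl methyl carbon that becomes C3.
Forward: rings A and B are bought; the protected syringoyl chloride is esterified onto the ring A phenol, base moves the aroyl group from oxygen to carbon to give the open-chain 1,3-diketone (C2–C3), acid closes ring C (the only ring made) through O1–C2, and hydrogenolysis frees the C4' phenol.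
Stereochemistry: the target has no stereocentre and no stereogenic double bond, so nothing has to be controlled.

Key step: step 5

Assumption: the ring A acetophenone (2'-hydroxy-4',5',6'-trimethoxyacetophenone) is taken as a catalogue compound, and the 1,3-diketone is drawn in its diketo form although it should exist largely as the chelated enol.

**Route**

Step 1
Reactants: 1 syringic acid (4-hydroxy-3,5-dimethoxybenzoic acid)
Product: 2 benzyl 4-(benzyloxy)-3,5-dimethoxybenzoate
Conditions: BnBr (2.5 equiv), K2CO3 (3 equiv), DMF, 60 °C
Reagents that add atoms: benzyl bromide, BrCc1ccccc1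
Why: Williamson etherification of the phenoxide and SN2 O-alkylation of the carboxylate by the same electrophile should benzylate both acidic sites in one operation, the benzyl ether being chosen because it tolerates base, acid chloride formation and the later acid cyclisation yet leaves by hydrogenolysis.

Step 2
Reactants: 2 benzyl 4-(benzyloxy)-3,5-dimethoxybenzoate
Product: 3 4-(benzyloxy)-3,5-dimethoxybenzoic acid
Conditions: 2 M aq NaOH, MeOH–THF, 65 °C; then 1 M HCl to pH 2
Reagents that add atoms: sodium hydroxide, [Na+].[OH-]
Why: Saponification (base-mediated acyl substitution) should cleave only the benzyl ester, because the aryl benzyl ether and the methyl ethers are inert to hydroxide, and the acid should precipitate on acidification.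

Step 3
Reactants: 3 4-(benzyloxy)-3,5-dimethoxybenzoic acid
Product: 4 4-(benzyloxy)-3,5-dimethoxybenzoyl chloride
Conditions: (COCl)2 (1.5 equiv), DMF (cat.), CH2Cl2, 0 °C to rt; evaporate, crude used directly
Reagents that add atoms: oxalyl chloride, O=C(Cl)C(=O)Cl
Why: DMF-catalysed acid chloride formation with oxalyl chloride is a standard carboxyl activation that gives only gaseous by-products and should leave the benzyl and methyl ethers untouched.

Step 4
Reactants: 4 4-(benzyloxy)-3,5-dimethoxybenzoyl chloride; 5 1-(2-hydroxy-4,5,6-trimethoxyphenyl)ethan-1-one (2'-hydroxy-4',5',6'-trimethoxyacetophenone)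
Product: 6 2-acetyl-3,4,5-trimethoxyphenyl 4-(benzyloxy)-3,5-dimethoxybenzoate
Conditions: pyridine, DMAP (0.1 equiv), 0 °C to rt
Reagents that add atoms: none
Why: Pyridine/DMAP-mediated O-acylation (nucleophilic acyl substitution through an acylpyridinium ion) should esterify the single phenol of 5 despite its hydrogen bond to the acetyl group, and under these weakly basic conditions the acetyl methyl is not enolised, so acylation stays on oxygen.

Step 5
Reactants: 6 2-acetyl-3,4,5-trimethoxyphenyl 4-(benzyloxy)-3,5-dimethoxybenzoate
Product: 9 1-[4-(benzyloxy)-3,5-dimethoxyphenyl]-3-(2-hydroxy-4,5,6-trimethoxyphenyl)propane-1,3-dione, via lithium enolate 7 (not isolated), via cyclic lithium alkoxide 8 (not isolated)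
Conditions: LiN(SiMe3)2 (3 equiv), THF, −78 °C to rt; then 1 M HCl
Reagents that add atoms: none
Why: LiN(SiMe3)2 removes a proton from the acetyl methyl group, the only enolisable position, to give lithium enolate 7, whose carbon adds to the neighbouring aryl ester carbonyl to form the six-membered cyclic alkoxide 8. Collapse of 8 expels the ring A phenoxide, so the aroyl group has moved from oxygen to carbon and the C2–C3 bond is made; a second equivalent of base turns the 1,3-diketone into its stabilised enolate, which holds the material there until the acid quench releases 9. This is the Baker–Venkataraman rearrangement, an intramolecular Claisen condensation well known for ortho-aroyloxyacetophenones. No ring persists in the product, since the transient ring of 8 forms by 6-exo-trig addition and reopens, and no stereocentre survives, the carbinol carbon of 8 being racemic and lost on collapse. The selectivity needed is a single C-acylation without cleavage of the ester: the ortho placement of ester and acetyl group on ring A makes the transfer intramolecular, the diketone enolate is too stabilised to be acylated again, and the hindered amide base is not nucleophilic toward the ester.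

Step 6
Reactants: 9 1-[4-(benzyloxy)-3,5-dimethoxyphenyl]-3-(2-hydroxy-4,5,6-trimethoxyphenyl)propane-1,3-dione
Product: 10 2-[4-(benzyloxy)-3,5-dimethoxyphenyl]-5,6,7-trimethoxy-4H-chromen-4-one
Conditions: H2SO4 (cat.), AcOH, 95 °C
Reagents that add atoms: none
Why: Acid-catalysed cyclodehydration, the usual closure of ortho-hydroxydibenzoylmethanes to flavones, should let the ring A phenol add 6-exo-trig to the protonated aroyl carbonyl and lose water to give the 4-pyranone ring C, the regiochemistry being fixed because this is the only hydroxyl and only the distal carbonyl gives a six-membered ring.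

Step 7
Reactants: 10 2-[4-(benzyloxy)-3,5-dimethoxyphenyl]-5,6,7-trimethoxy-4H-chromen-4-one
Product: 11 ageconyflavone C (2-(4-hydroxy-3,5-dimethoxyphenyl)-5,6,7-trimethoxy-4H-chromen-4-one)
Conditions: H2 (1 atm), 10% Pd/C, EtOAc–MeOH, rt
Reagents that add atoms: none
Why: Catalytic hydrogenolysis of the benzyl aryl ether should free the C4' phenol while the five methyl ethers and the chromone are left alone at atmospheric pressure and room temperature, provided the reaction is stopped at full conversion.

**Compound list**

1 | syringic acid (4-hydroxy-3,5-dimethoxybenzoic acid) | COc1cc(C(=O)O)cc(OC)c1O | starting material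
2 | benzyl 4-(benzyloxy)-3,5-dimethoxybenzoate | COc1cc(C(=O)OCc2ccccc2)cc(OC)c1OCc1ccccc1 | intermediate
3 | 4-(benzyloxy)-3,5-dimethoxybenzoic acid | COc1cc(C(=O)O)cc(OC)c1OCc1ccccc1 | intermediate
4 | 4-(benzyloxy)-3,5-dimethoxybenzoyl chloride | COc1cc(C(=O)Cl)cc(OC)c1OCc1ccccc1 | intermediate
5 | 1-(2-hydroxy-4,5,6-trimethoxyphenyl)ethan-1-one | CC(=O)c1c(O)cc(OC)c(OC)c1OC | starting material
6 | 2-acetyl-3,4,5-trimethoxyphenyl 4-(benzyloxy)-3,5-dimethoxybenzoate | COc1cc(C(=O)Oc2cc(OC)c(OC)c(OC)c2C(C)=O)cc(OC)c1OCc1ccccc1 | intermediate
7 | lithium 1-[2-{[4-(benzyloxy)-3,5-dimethoxybenzoyl]oxy}-4,5,6-trimethoxyphenyl]ethen-1-olate (lithium enolate of 6, not isolated) | COc1cc(C(=O)Oc2cc(OC)c(OC)c(OC)c2C(=C)[O-])cc(OC)c1OCc1ccccc1.[Li+] | intermediate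
8 | lithium 2-[4-(benzyloxy)-3,5-dimethoxyphenyl]-5,6,7-trimethoxy-4-oxo-3,4-dihydro-2H-chromen-2-olate (racemic cyclic alkoxide, not isolated) | COc1cc(C2([O-])CC(=O)c3c(OC)c(OC)c(OC)cc3O2)cc(OC)c1OCc1ccccc1.[Li+] | intermediate
9 | 1-[4-(benzyloxy)-3,5-dimethoxyphenyl]-3-(2-hydroxy-4,5,6-trimethoxyphenyl)propane-1,3-dione | COc1cc(C(=O)CC(=O)c2c(O)cc(OC)c(OC)c2OC)cc(OC)c1OCc1ccccc1 | intermediate
10 | 2-[4-(benzyloxy)-3,5-dimethoxyphenyl]-5,6,7-trimethoxy-4H-chromen-4-one | COc1cc(-c2cc(=O)c3c(OC)c(OC)c(OC)cc3o2)cc(OC)c1OCc1ccccc1 | intermediate
11 | ageconyflavone C (2-(4-hydroxy-3,5-dimethoxyphenyl)-5,6,7-trimethoxy-4H-chromen-4-one) | COc1cc(-c2cc(=O)c3c(OC)c(OC)c(OC)cc3o2)cc(OC)c1O | target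

**Step count and risks**

Total step count: 7. Longest linear sequence: 7 steps (1 to 11); acetophenone 5 enters at step 4.

Steps most likely to fail:

Step 5. The aryl ester may be cleaved back to the phenol, by adventitious hydroxide or by intermolecular acyl transfer, faster than the twisted, doubly ortho-substituted acetyl group is enolised. The fallback sets out from 5 and 4 and returns at 9. Acetophenone 5 would be deprotonated twice with LiN(SiMe3)2 (3.2 equiv, THF, −78 to −10 °C) to give dilithium 3,4,5-trimethoxy-2-(1-oxidoethenyl)phenolate F1, and acid chloride 4 would be added at −78 °C. Intermolecular C-acylation of the enolate carbon is a crossed Claisen condensation of a preformed dianion, and any O-acylated material would be rearranged in the same flask by the excess base. After an acid quench this should give diketone 9, where the route is rejoined.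

Step 6. The hot acid may strip the benzyl group and let the freed benzyl cation alkylate the electron-rich C8 position of ring A, or the dehydration may stall before the pyranone is formed. The fallback sets out from 5 and returns at 10, closing ring C oxidatively without strong acid. Purchased syringaldehyde would be benzylated (benzyl bromide, K2CO3, DMF, 60 °C) to 4-(benzyloxy)-3,5-dimethoxybenzaldehyde F2. Claisen–Schmidt condensation of this aldehyde with 5 (KOH, EtOH, rt) should give (E)-3-[4-(benzyloxy)-3,5-dimethoxyphenyl]-1-(2-hydroxy-4,5,6-trimethoxyphenyl)prop-2-en-1-one F3. Heating the chalcone with catalytic iodine in DMSO at 120 °C (oxa-Michael addition followed by dehydrogenation) should then give flavone 10.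

Step 7. Saturation of the C2–C3 double bond of the pyranone may accompany the C–O hydrogenolysis, or the hydrogenolysis may stall through poor solubility of the flavone. The fallback sets out from 9 and returns at 11, removing the benzyl group before ring C exists. Hydrogenolysis of diketone 9 (H2, 10% Pd/C, EtOAc, rt) should give 1-(4-hydroxy-3,5-dimethoxyphenyl)-3-(2-hydroxy-4,5,6-trimethoxyphenyl)propane-1,3-dione F4. Cyclodehydration of this phenol with catalytic H2SO4 in AcOH at 95 °C should give 11 directly. Only the ring A hydroxyl can reach a carbonyl through a six-membered ring, the C4' hydroxyl being para to its own carbonyl.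

**Further compounds**

F1 | step 5 | dilithium 3,4,5-trimethoxy-2-(1-oxidoethenyl)phenolate | [Li+].[Li+].C=C([O-])c1c([O-])cc(OC)c(OC)c1OC
F2 | step 6 | 4-(benzyloxy)-3,5-dimethoxybenzaldehyde | COc1cc(C=O)cc(OC)c1OCc1ccccc1
F3 | step 6 | (E)-3-[4-(benzyloxy)-3,5-dimethoxyphenyl]-1-(2-hydroxy-4,5,6-trimethoxyphenyl)prop-2-en-1-one | COc1cc(/C=C/C(=O)c2c(O)cc(OC)c(OC)c2OC)cc(OC)c1OCc1ccccc1
F4 | step 7 | 1-(4-hydroxy-3,5-dimethoxyphenyl)-3-(2-hydroxy-4,5,6-trimethoxyphenyl)propane-1,3-dione | COc1cc(C(=O)CC(=O)c2c(O)cc(OC)c(OC)c2OC)cc(OC)c1O
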